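The target is cut at the methylene bridge into an aspidinol-type ring A ketone that carries the (R)-2-methylbutanoyl group and a 5,7-dihydroxy-2,2,6-trimethylchroman-4-one (aromatic ring B, pyranone ring C). Everything rests on closing ring C through its C2–C3 bond: a rhodium carbenoid at C3, made from an aryl diazomethyl ketone, inserts into the tertiary C–H bond of an ortho isopropyl ether. The step exploits the fact that C2, the gem-dimethyl carbon bound to O1, is simply the methine of an isopropyl ether whose C–H bond is activated by O1 and lies six atoms from C3. The precursor is thus an open-chain diazoketone bearing an ordinary O-isopropyl group.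

Key step: step 7

Remark on the chemistry: the stereocentre in CC[C@@H](C)C(=O)Ar is R, (R)-2-methylbutanoic acid is assumed to be purchasable as the single enantiomer, and chromanone numbering (O1, C2, C3, C4, C4a, C5 to C8, C8a) is used for rings B and C.

Step 1
Reactants: 1 (R)-2-methylbutanoic acid; 2 2-methylbenzene-1,3,5-triol (2-methylphloroglucinol)
Product: 4 (2R)-2-methyl-1-(2,4,6-trihydroxy-3-methylphenyl)butan-1-one, via acid chloride 3 (not isolated)
Conditions: (COCl)2, cat. DMF, CH2Cl2, 0 °C to rt; then 2, AlCl3 (3.5 equiv), PhNO2/CH2Cl2, 0 °C to rt; cold 1 M HCl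
Reagents that add atoms: oxalyl chloride, O=C(Cl)C(=O)Cl (supplies only the chlorine of 3; no atom of it remains in 4)
Why: Friedel–Crafts C-acylation of the very electron-rich triol at one of its two equivalent free ring positions; the stereocentre is bought with 1 and should survive because acylation is fast at low temperature and the product ketone is held as an aluminium chelate that resists enolisation.

Step 2
Reactants: 4 (2R)-2-methyl-1-(2,4,6-trihydroxy-3-methylphenyl)butan-1-one
Product: 5 (2R)-1-(2,6-dihydroxy-4-methoxy-3-methylphenyl)-2-methylbutan-1-one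
Conditions: Me2SO4 (1.0 equiv), K2CO3 (1.1 equiv), acetone, 0 °C to rt
Reagents that add atoms: dimethyl sulfate, COS(=O)(=O)OC
Why: Williamson-type O-methylation that should select the 4-OH, the most acidic hydroxyl (para to the acyl group) and the only one that cannot hydrogen-bond to the ketone, while the weak base leaves the alpha stereocentre untouched.

Step 3
Reactants: 2 2-methylbenzene-1,3,5-triol
Product: 6 1-(2,4,6-trihydroxy-3-methylphenyl)ethan-1-one
Conditions: AcCl (1.05 equiv), AlCl3 (3.5 equiv), PhNO2/CH2Cl2, 0 °C to rt; 1 M HCl
Reagents that add atoms: acetyl chloride, CC(=O)Cl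
Why: Friedel–Crafts acylation in which the two free positions of 2 are equivalent, so a single C-acetyl product is expected.

Step 4
Reactants: 6 1-(2,4,6-trihydroxy-3-methylphenyl)ethan-1-one
Product: 7 1-[2-hydroxy-3-methyl-4,6-di(propan-2-yloxy)phenyl]ethan-1-one
Conditions: 2-bromopropane (2.4 equiv), K2CO3 (2.5 equiv), DMF, 50 °C
Reagents that add atoms: 2-bromopropane, CC(C)Br
Why: Williamson etherification in which the para 4-OH and then the less hindered ortho 6-OH are alkylated by the secondary halide while the 2-OH, wedged between the C-methyl and acetyl groups and chelated to the carbonyl, stays free, so the isopropyl group that will become C2 sits on the oxygen next to the unsubstituted ring carbon (any 2,4-dialkylated isomer is removed by chromatography).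

Step 5
Reactants: 7 1-[2-hydroxy-3-methyl-4,6-di(propan-2-yloxy)phenyl]ethan-1-one
Product: 8 1-[2-methoxy-3-methyl-4,6-di(propan-2-yloxy)phenyl]ethan-1-one
Conditions: Me2SO4 (1.5 equiv), K2CO3 (3 equiv), acetone, reflux
Reagents that add atoms: dimethyl sulfate, COS(=O)(=O)OC
Why: forced Williamson O-methylation of the remaining chelated phenol, which removes the only O–H bond a carbenoid could attack and installs a group that BCl3 later cleaves by chelation.

Step 6
Reactants: 8 1-[2-methoxy-3-methyl-4,6-di(propan-2-yloxy)phenyl]ethan-1-one
Product: 10 2-diazo-1-[2-methoxy-3-methyl-4,6-di(propan-2-yloxy)phenyl]ethan-1-one, via trifluoroacetyl diketone 9 (not isolated)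
Conditions: LiN(SiMe3)2 (1.1 equiv), THF, −78 °C; CF3CO2CH2CF3 (1.2 equiv); aq. NH4Cl; then MsN3 (1.5 equiv), Et3N (1.5 equiv), H2O (1 equiv), MeCN, rt
Reagents that add atoms: methanesulfonyl azide, CS(=O)(=O)N=[N+]=[N-] (the two diazo nitrogens of 10); 2,2,2-trifluoroethyl trifluoroacetate, O=C(OCC(F)(F)F)C(F)(F)F (the trifluoroacetyl group of 9 only, lost again)
Why: detrifluoroacetylative Regitz diazo transfer, in which Claisen trifluoroacetylation of the kinetic methyl ketone enolate activates the alpha carbon and diazo transfer from the sulfonyl azide to diketone 9 is followed by loss of the trifluoroacetyl group as the N-sulfonyl amide.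

Step 7
Reactants: 10 2-diazo-1-[2-methoxy-3-methyl-4,6-di(propan-2-yloxy)phenyl]ethan-1-one
Product: 11 5-methoxy-2,2,6-trimethyl-7-(propan-2-yloxy)-2,3-dihydro-4H-chromen-4-one
Conditions: Rh2(OAc)4 (1 mol %), CH2Cl2, 40 °C, slow addition of 10 at high dilution
Reagents that add atoms: none
Why: Rh2(OAc)4 expels N2 from 10 to give an electrophilic rhodium carbenoid at C3, which inserts through a concerted, hydride-transfer-like three-centre transition state into the tertiary C–H bond of the ortho isopropyl ether, so that the methine becomes C2 and the new C2–C3 bond closes ring C. The closest known reaction type is the dirhodium-carboxylate-catalysed intramolecular C–H insertion of ortho-alkoxyaryl diazomethyl ketones alpha to the ether oxygen, which gives chroman-4-ones. Ring C (O1, C2, C3, C4, C4a, C8a) closes as a six-membered ring by a formal 1,6-C–H insertion, the only C–H insertion geometry open to this tether because the five-membered alternative would end on oxygen. No stereocentre is formed, since C2 carries two methyl groups and C3 becomes a methylene. The step needs site selectivity for the O–CH(CH3)2 hydrogen over the ortho O–CH3 hydrogens and chemoselectivity over oxonium-ylide chemistry: the tertiary, oxygen-stabilised C–H bond is far more hydridic than a methoxy C–H bond, the 4-isopropoxy group is out of reach, an ylide at the methoxy oxygen has no easy rearrangement path and reverts to the carbenoid, and no O–H, allyl or benzyl group is present. Slow addition suppresses carbene dimerisation, and the ring B regiochemistry (methyl at C6, hydrogen at C8) is fixed because only the oxygen next to the free aromatic CH carries an isopropyl group.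

Step 8
Reactants: 11 5-methoxy-2,2,6-trimethyl-7-(propan-2-yloxy)-2,3-dihydro-4H-chromen-4-one
Product: 12 5,7-dihydroxy-2,2,6-trimethyl-2,3-dihydro-4H-chromen-4-one
Conditions: BCl3 (5 equiv), CH2Cl2, −78 to 0 °C; H2O
Reagents that add atoms: none
Why: Lewis-acid ether cleavage in which BCl3 dealkylates the aryl isopropyl ether and, through chelation with the C4 carbonyl, the peri 5-methoxy group, while the cyclic O1–C2 ether of ring C, whose oxygen is a weakly basic vinylogous ester oxygen, should survive at or below 0 °C.

Step 9
Reactants: 12 5,7-dihydroxy-2,2,6-trimethyl-2,3-dihydro-4H-chromen-4-one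
Product: 13 8-[(dimethylamino)methyl]-5,7-dihydroxy-2,2,6-trimethyl-2,3-dihydro-4H-chromen-4-one
Conditions: 40% aq. Me2NH (3 equiv), 37% aq. CH2O (1.2 equiv), EtOH, 0 °C to rt
Reagents that add atoms: formaldehyde, C=O; dimethylamine, CNC
Why: phenolic Mannich reaction at C8, the only unsubstituted carbon of ring B (ortho to the 7-OH, para to the 5-OH), with excess amine holding the product as the Mannich base so that no symmetrical diarylmethane forms.

Step 10
Reactants: 13 8-[(dimethylamino)methyl]-5,7-dihydroxy-2,2,6-trimethyl-2,3-dihydro-4H-chromen-4-one; 5 (2R)-1-(2,6-dihydroxy-4-methoxy-3-methylphenyl)-2-methylbutan-1-one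
Product: 15 8-({2,4-dihydroxy-6-methoxy-5-methyl-3-[(2R)-2-methylbutanoyl]phenyl}methyl)-5,7-dihydroxy-2,2,6-trimethyl-2,3-dihydro-4H-chromen-4-one (CNP0303209.1), via ortho-quinone methide 14 (not isolated)
Conditions: 13 (1.0 equiv), 5 (1.1 equiv), 1,4-dioxane, 90 °C, N2 sweep
Reagents that add atoms: none
Why: thermal loss of dimethylamine from the zwitterionic Mannich base gives ortho-quinone methide 14, which is trapped by Michael-type C-alkylation at the only free ring carbon of 5 (C5, between OMe and OH) followed by rearomatisation, cross-coupling being enforced because 13 has no free ring position, and the neutral conditions should leave the remote R stereocentre alone.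

Compound list
1 | (R)-2-methylbutanoic acid | CC[C@@H](C)C(=O)O | starting material
2 | 2-methylbenzene-1,3,5-triol (2-methylphloroglucinol) | Cc1c(O)cc(O)cc1O | starting material
3 | (R)-2-methylbutanoyl chloride | CC[C@@H](C)C(=O)Cl | intermediate (not isolated)
4 | (2R)-2-methyl-1-(2,4,6-trihydroxy-3-methylphenyl)butan-1-one | CC[C@@H](C)C(=O)c1c(O)c(C)c(O)cc1O | intermediate
5 | (2R)-1-(2,6-dihydroxy-4-methoxy-3-methylphenyl)-2-methylbutan-1-one | CC[C@@H](C)C(=O)c1c(O)c(C)c(OC)cc1O | intermediate
6 | 1-(2,4,6-trihydroxy-3-methylphenyl)ethan-1-one | CC(=O)c1c(O)c(C)c(O)cc1O | intermediate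
7 | 1-[2-hydroxy-3-methyl-4,6-di(propan-2-yloxy)phenyl]ethan-1-one | CC(=O)c1c(O)c(C)c(OC(C)C)cc1OC(C)C | intermediate
8 | 1-[2-methoxy-3-methyl-4,6-di(propan-2-yloxy)phenyl]ethan-1-one | CC(=O)c1c(OC)c(C)c(OC(C)C)cc1OC(C)C | intermediate
9 | 4,4,4-trifluoro-1-[2-methoxy-3-methyl-4,6-di(propan-2-yloxy)phenyl]butane-1,3-dione | O=C(CC(=O)C(F)(F)F)c1c(OC)c(C)c(OC(C)C)cc1OC(C)C | intermediate (not isolated)
10 | 2-diazo-1-[2-methoxy-3-methyl-4,6-di(propan-2-yloxy)phenyl]ethan-1-one | O=C(C=[N+]=[N-])c1c(OC)c(C)c(OC(C)C)cc1OC(C)C | intermediate
11 | 5-methoxy-2,2,6-trimethyl-7-(propan-2-yloxy)-2,3-dihydro-4H-chromen-4-one | CC1(C)CC(=O)c2c(OC)c(C)c(OC(C)C)cc2O1 | intermediate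
12 | 5,7-dihydroxy-2,2,6-trimethyl-2,3-dihydro-4H-chromen-4-one | CC1(C)CC(=O)c2c(O)c(C)c(O)cc2O1 | intermediate
13 | 8-[(dimethylamino)methyl]-5,7-dihydroxy-2,2,6-trimethyl-2,3-dihydro-4H-chromen-4-one | CC1(C)CC(=O)c2c(O)c(C)c(O)c(CN(C)C)c2O1 | intermediate
14 | 5-hydroxy-2,2,6-trimethyl-8-methylidene-2,3-dihydro-4H-chromene-4,7(8H)-dione (ortho-quinone methide) | C=C1C(=O)C(C)=C(O)C2=C1OC(C)(C)CC2=O | intermediate (not isolated)
15 | 8-({2,4-dihydroxy-6-methoxy-5-methyl-3-[(2R)-2-methylbutanoyl]phenyl}methyl)-5,7-dihydroxy-2,2,6-trimethyl-2,3-dihydro-4H-chromen-4-one | CC[C@@H](C)C(=O)c1c(O)c(C)c(OC)c(Cc2c(O)c(C)c(O)c3c2OC(C)(C)CC3=O)c1O | target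

Total step count: 10. Longest linear sequence: 8 steps (steps 3 to 10, from 2 to 15).

Steps most likely to fail

Step 7. The carbenoid may be diverted into oxonium-ylide formation at an ether oxygen with loss of propene or alkyl shift, or into insertion at the methoxy group. The fallback builds ring C by a Kabbe condensation instead and sets out from 8. BCl3 (1.0 equiv, CH2Cl2, −78 °C) should remove only the isopropyl group that is ortho to and chelated with the acetyl carbonyl, giving 1-[6-hydroxy-2-methoxy-3-methyl-4-(propan-2-yloxy)phenyl]ethan-1-one F1. Heating F1 with acetone and pyrrolidine (EtOH, reflux) brings about aldol condensation to the enone and oxa-Michael closure through the freed phenol, and the route is rejoined at 11.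

Step 10. Amine loss may be slow, the diarylmethane may scramble into symmetrical dimers on prolonged heating, or the alpha stereocentre may erode in the warm amine-containing medium. The fallback is the direct one-pot condensation and sets out from 12 and 5. The two phenols are stirred with 37% aq. CH2O (one equivalent per pair) in dilute aqueous-methanolic NaOH at 0 °C, then acidified, and 15 is separated by chromatography from the two symmetrical methylene-bis by-products. This returns directly to 15 and isolates no new compound (F0).

Step 1. The configuration may erode by ketene formation from the acylium species or by Lewis-acid-promoted enolisation of the ketone. The fallback delivers the acyl group without a Lewis acid and sets out from 2 and 1. Triol 2 is converted with MOMCl and iPr2NEt (CH2Cl2) into 1,3,5-tris(methoxymethoxy)-2-methylbenzene F2. Acid 1 is converted with MeNHOMe·HCl, EDC·HCl and N-methylmorpholine into (2R)-N-methoxy-N,2-dimethylbutanamide F3. Directed ortho-lithiation of F2 (n-BuLi, THF, 0 °C; the two positions between MOM ethers are equivalent) and addition of F3 at −78 °C give, by Weinreb ketone synthesis, (2R)-2-methyl-1-[2,4,6-tris(methoxymethoxy)-3-methylphenyl]butan-1-one F4. HCl in MeOH at rt removes the three MOM groups and the route is rejoined at 4.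

Further compounds
F1 | step 7 | 1-[6-hydroxy-2-methoxy-3-methyl-4-(propan-2-yloxy)phenyl]ethan-1-one | CC(=O)c1c(OC)c(C)c(OC(C)C)cc1O
F0 | step 10 | none | none
F2 | step 1 | 1,3,5-tris(methoxymethoxy)-2-methylbenzene | Cc1c(OCOC)cc(OCOC)cc1OCOC
F3 | step 1 | (2R)-N-methoxy-N,2-dimethylbutanamide | CC[C@@H](C)C(=O)N(C)OC
F4 | step 1 | (2R)-2-methyl-1-[2,4,6-tris(methoxymethoxy)-3-methylphenyl]butan-1-one | CC[C@@H](C)C(=O)c1c(OCOC)c(C)c(OCOC)cc1OCOC
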